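G is the reagent and X the solid it must meet. On the list of suspects, G gives Z, and Z with D gives J, which goes on to E, so each J or E costs one G and one X.

| setting | south-east | north-east | flask |
|---|---|---|---|
| X | 0.26 M | 0.26 M | 0.26 M |
| G | 0.14 M (fed, over 5.0 min) | 0.57 M (fed, over 5.0 min) | 0.286 M (fed, over 5.0 min) |
| remark | run made earlier; the fed solution adds 0.25 times the starting volume | run made earlier; the fed solution adds 0.25 times the starting volume | the fed solution adds 0.25 times the starting volume |
| time |  |  | 15 h |

| run | time / h | J / % |
|---|---|---|
| south-east | 1.33 | 8.3 |
| south-east | 2.50 | 16.6 |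
| south-east | 4.00 | 24.1 |
| south-east | 6.00 | 20.0 |
| south-east | 10.0 | 6.6 |
| north-east | 1.33 | 9.0 |
| north-east | 2.50 | 19.7 |
| north-east | 4.00 | 32.1 |
| north-east | 6.00 | 38.6 |
| north-east | 10.0 | 20.0 |

(readings scatter by 1 percentage point)

- percentages count the X that a species holds: one Q counts as two
- every charge counts on the volume at the start, and the solution that is fed holds the whole dose
- solid, in amounts per volume of the solution: X
- on the list of suspects stand: L <-> D; G -> Z; D + Z -> J; 2 D -> Q; X <-> L; J -> E
- at the start none of X is in solution

1. when, up to 15 h, the flask holds most J
2. the amount of J, in percent of the X charged, at that time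

The flask has a cover w of 1.10, cover being the equivalents of G charged per X charged. South-east has 0.538 and north-east 2.19. By the count above, J plus E stays within the smaller of w and 1, as a share of the X charged. This is the ceiling, set by the limiting reagent: G below 1, X above it.

A first estimate takes the highest readings, 24.1% at 4.00 h in south-east and 38.6% at 6.00 h in north-east, and interpolates linearly in w. That gives 29.0% for the flask.

The objection is that the flask and north-east both stand above 1, so they share a ceiling of 100%. The better estimate is then north-east's highest reading.

That too meets an objection. The flask's spare cover, 0.100, is far less than north-east's 1.19, so Z should thin out sooner while J goes on to E. This small term is the correction. The reckoning here therefore commits to the midpoint, 33.8%, at 5.00 h.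

The forecast says 33% at 5.5 h, lower and later than this, and it finds that “it is barely in excess”.

The flask reaches 36.0% at 5.76 h, and the forecast stands within the tolerance on both.

    L ⇌ D (K = 1.33, k = 0.00827 /min)
    G → Z (k = 0.116 /min)
    D + Z → J (k = 1.89 /M/min)
    2 D → Q (k = 2.26 /M/min)
    X ⇌ L, rate k5*(cs5 - [L]) while solid is left; crystals form when [L] > cs5 (solubility = 0.0990 M, k = 0.0156 /min)
    J → E (k = 0.00507 /min)

At that time the flask already holds 36.2% as E. With its ceiling of 100%, the flask stands at 150 h with 96.0% as E and 4.03% as Q, and Z is still at 0.0292 M. The neighbour flask with 0.11 M of G has a cover of 0.423, so its ceiling is 42.3%. At 15.0 h its J plus E holds 42.3% and its Q 55.7%, and its best J is 20.7%.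

The numbers in the tables stem from a simulated flask for an exercise; the scatter is artificial.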